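The e-folding is the unit to count in: a substrate has spent one when it has fallen by a factor e from its charge. If each substrate goes in proportion to its own concentration, under the same partner and the same single-handed catalyst, their shared time course cancels from the ratio of e-foldings. I call that ratio s, the selectivity factor: e-foldings of the left-handed substrate per e-folding of the right-handed one.

in all of them: left-handed substrate 0.10 M; right-handed substrate 0.10 M

| flask | partner | protic impurity | precatalyst | remark | time |
|---|---|---|---|---|---|
| Saturday's | 0.20 M | 5 mM | 0.11 mM | run made earlier |  |
| Friday's | 0.20 M | 5 mM | 0.17 mM | run made earlier |  |
| flask | 0.200 M | 5.00 mM | 0.22 mM |  | 10 d |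

| run | time / d | left-handed substrate / % | right-handed substrate / % |
|---|---|---|---|
| Saturday's | 1.67 | 30 | 37 |
| Saturday's | 4.00 | 10 | 24 |
| Saturday's | 8.00 | 5 | 11 |
| Saturday's | 12.0 | 0 | 8 |
| Friday's | 3.00 | 10 | 24 |
| Friday's | 6.00 | 3 | 12 |
| Friday's | 10.0 | 2 | 10 |
| Friday's | 12.0 | 1 | 7 |

(scatter of a reading: 1.5 percentage points)

- part of the left-handed substrate and right-handed substrate charged together that has reacted at 10 d
- excess of left-handed product over right-handed product in the product at 10 d
- excess of right-handed substrate over left-handed substrate among what is left of the two at 10 d

- catalyst is single-handed; left-handed substrate and right-handed substrate are mirror images of each other, charged as a racemate, each of them at the stated concentration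
- the numbers in the tables scatter with a standard deviation of 1.5 percentage points
- an excess is the difference of the two amounts in percent of their sum
- an excess is below zero if the other one leads

Each substrate is charged as 0.5 of the total, so one reading from each run gives:

Saturday, 4.00 d: s = 2.19
Friday, 6.00 d: s = 1.97
mean: s = 2.08

Friday reads at 3.00 d what Saturday reads at 4.00 d, so more precatalyst runs the same course sooner. The new flask holds [precatalyst] = 0.22 mM, more than Friday's 0.17 mM. So I judge it level at 10 d with the last readings of both runs, taken at 12.0 d, and put the right-handed substrate at their mean:

right-handed left: 7.50%

There are two ways to the excess from here. Read directly at 12.0 d, it is 100% on Saturday and 75.0% on Friday. Through s, the left-handed substrate follows from the right-handed level: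

left-handed left: 0.963%
excess of right-handed substrate: 77.2%

The two ways part on Saturday's run. The direct way cheats there: it divides by the sum of the two readings, 8.00%, and each reading carries a scatter of 1.5 percentage points. I keep the second way, which also gives 91.5% reacted and a product excess of 7.14%.

The forecast, from the same runs, says 94%, 5.3% and 83%, on the ground that “extra precatalyst buys little”, and its substrate excess stands above mine.

The new flask gives 90.9% reacted, a product excess of 7.57% and a substrate excess of 75.7%.

    partner + catalyst + left-handed substrate → catalyst + left-handed product (k = 79.0 M⁻² min⁻¹)
    partner + catalyst + right-handed substrate → catalyst + right-handed product (k = 38.0 M⁻² min⁻¹)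
    partner + protic impurity → quenched reagent (k = 0.0990 M⁻¹ min⁻¹)
    partner + precatalyst → catalyst + spent reagent (k = 9.70 × 10⁻⁴ M⁻¹ min⁻¹)

The new flask leaves 2.2% of its left-handed charge and 16% of its right-handed charge, so s = 2.08. The neighbour with 0.080 M of partner leaves 52% and 73%, so s = 2.08. At 10.0 d in the new flask, the partner's half-life by the right-handed step is 6.9 d, shorter than the 24 d by the left-handed step. The left-handed step then uses partner at 0.29 of the right-handed step's rate.

The numbers in the tables come from a simulation with constants of no real substance.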